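**Retrosynthetic overview**

1. Target ⇒ macrocyclic C1 alcohol + silyl-protected 4-iodophenol + CO (palladium alkoxycarbonylation), then desilylation.
2. Ten-membered ring (the only ring, closed late) ⇒ acyclic bis[(E)-alkenyl iodide] + ethylene-derived 1,2-bis(boronate). A 12-membered cyclic bis(boronate) contracts twice (12 → 11 → 10) by iodine-triggered 1,2-shifts from boron to carbon, forming C4–C5 and C6–C7 and both Z-alkenes.
3. Bis(alkenyl iodide) ⇒ 1,7-diyne, by methylalumination–iodination (C3 methyl, C4–I) and hydrozirconation–iodination (C7–I).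
4. Diyne ⇒ 3-methylbutanal + but-2-ynal (anti aldol sets C9 and C10) + propargyl bromide (reagent-controlled propargylation sets C1).

Assumption: but-2-ynal, (+)-Ipc2BOMe and tert-butyl(4-iodophenoxy)dimethylsilane (4-iodophenol carrying a silyl protecting group) are bought; locants C1–C10 are those of the target ring (C1 ester carbon, C3=C4 and C7=C8 alkenes, C9 carbinol, C10 isopropyl carbon).

**Route**

Step 1
Reactants: 1 3-methylbutanal; 2 but-2-ynal
Product: 3 (2S,3R)-3-hydroxy-2-(propan-2-yl)hex-4-ynal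
Conditions: L-proline (20 mol%), DMF, 4 °C; 1 added over 24 h to 2 (2 equiv)
Reagents that add atoms: none
Why: Proline enamine catalysis (direct cross-aldol): the enamine of 1 attacks the non-enolisable, more electrophilic ynal through the hydrogen-bonded chair-like transition state, which gives the anti adduct and sets C10 and C9; slow addition of 1 suppresses its self-aldol.

Step 2
Reactants: 3 (2S,3R)-3-hydroxy-2-(propan-2-yl)hex-4-ynal
Product: 4 (2S,3R)-3-[(tert-butyldimethylsilyl)oxy]-2-(propan-2-yl)hex-4-ynal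
Conditions: TBSOTf, 2,6-lutidine, CH2Cl2, −78 °C
Reagents that add atoms: tert-butyldimethylsilyl trifluoromethanesulfonate, CC(C)(C)[Si](C)(C)OS(=O)(=O)C(F)(F)F
Why: Silylation of a secondary alcohol with a silyl triflate and a hindered base at low temperature caps the C9 hydroxyl, so that the later C1 hydroxyl is the only free one, without epimerising the α-stereocentre.

Step 3
Reactants: 4 (2S,3R)-3-[(tert-butyldimethylsilyl)oxy]-2-(propan-2-yl)hex-4-ynal; 5 3-bromoprop-1-yne
Product: 8 (4R,5R,6R)-6-[(tert-butyldimethylsilyl)oxy]-5-(propan-2-yl)nona-1,7-diyn-4-ol, via allenylmagnesium bromide 6 (not isolated), via B-allenyldiisopinocampheylborane 7 (not isolated)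
Conditions: 5, Mg, HgCl2 (1 mol%), Et2O, 0 °C; (+)-Ipc2BOMe, Et2O, −78 → 0 °C; 4, −100 → −78 °C; NaOH, H2O2
Reagents that add atoms: magnesium, [Mg] (stays in 6 only); (+)-B-methoxydiisopinocampheylborane, COB([C@H]1C[C@H]2C[C@@H]([C@@H]1C)C2(C)C)[C@H]1C[C@H]2C[C@@H]([C@@H]1C)C2(C)C (boron and terpene groups stay in 7 only)
Why: Brown-type asymmetric allenylboration (SE2′ transfer through a six-membered chair transition state gives the homopropargylic alcohol): the (−)-α-pinene-derived borane delivers the propargyl group to the Re face of the aldehyde and sets C1 as R (1,3-syn to the C9 oxygen) under reagent control, the substrate bias being small because the two α-substituents are of similar size.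

Step 4
Reactants: 8 (4R,5R,6R)-6-[(tert-butyldimethylsilyl)oxy]-5-(propan-2-yl)nona-1,7-diyn-4-ol
Product: 10 (1E,4R,5R,6R)-6-[(tert-butyldimethylsilyl)oxy]-1-iodo-2-methyl-5-(propan-2-yl)non-1-en-7-yn-4-ol, via alkenyldimethylalane 9 (not isolated)
Conditions: Me3Al (4 equiv), Cp2ZrCl2 (0.3 equiv), H2O (1.5 equiv), CH2Cl2, −30 → 0 °C; I2, THF, −30 °C
Reagents that add atoms: trimethylaluminium, C[Al](C)C (methyl carbon in 9 and 10, aluminium in 9 only); iodine, II
Why: Negishi zirconium-catalysed methylalumination: syn addition of Me–Al across the terminal alkyne (much faster than across the internal, hindered alkyne) puts the methyl on C3 and aluminium on C4, and iodinolysis with retention gives the (E)-alkenyl iodide.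

Step 5
Reactants: 10 (1E,4R,5R,6R)-6-[(tert-butyldimethylsilyl)oxy]-1-iodo-2-methyl-5-(propan-2-yl)non-1-en-7-yn-4-ol
Product: 12 (1E,4R,5R,6R,7E)-6-[(tert-butyldimethylsilyl)oxy]-1,8-diiodo-2-methyl-5-(propan-2-yl)nona-1,7-dien-4-ol, via alkenylzirconocene chloride 11 (not isolated)
Conditions: Cp2Zr(H)Cl (3 equiv), THF, 0 → 40 °C; I2, THF, 0 °C
Reagents that add atoms: Cp2Zr(H)Cl, [H][Zr](Cl)(C1C=CC=C1)C1C=CC=C1 (zirconium in 11 only); iodine, II
Why: Hydrozirconation–iodination: syn addition of Zr–H places zirconium on the less hindered, methyl-bearing alkyne carbon (C7) and hydrogen on C8, and iodinolysis with retention gives the (E)-2-iodoalkene, the geometry that the stereoinvertive coupling of step 7 needs.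

Step 6
Reactants: 13 ethene
Product: 14 2,2'-(ethane-1,2-diyl)bis(4,4,5,5-tetramethyl-1,3,2-dioxaborolane)
Conditions: B2pin2, Pt(dba)2 (3 mol%), toluene, 50 °C, ethene (1 atm)
Reagents that add atoms: bis(pinacolato)diboron, CC1(C)OB(OC1(C)C)B1OC(C)(C)C(C)(C)O1
Why: Platinum-catalysed diboration of an alkene (oxidative addition of the B–B bond, ethene insertion, reductive elimination) gives the two-carbon 1,2-bis(boronate) that becomes C5–C6.

Step 7
Reactants: 12 (1E,4R,5R,6R,7E)-6-[(tert-butyldimethylsilyl)oxy]-1,8-diiodo-2-methyl-5-(propan-2-yl)nona-1,7-dien-4-ol; 14 2,2'-(ethane-1,2-diyl)bis(4,4,5,5-tetramethyl-1,3,2-dioxaborolane)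
Product: 17 (1R,3Z,7Z,9S,10R)-9-[(tert-butyldimethylsilyl)oxy]-3,7-dimethyl-10-(propan-2-yl)cyclodeca-3,7-dien-1-ol, via trilithio species 15 (not isolated), via cyclic bis(boronate) complex 16 (not isolated)
Conditions: tBuLi (5.1 equiv), THF/Et2O, −78 °C; 14 (1.0 equiv) added over 6 h, 1 mM, −78 → −40 °C; I2 (2.5 equiv), THF, −78 °C; NaOMe (8 equiv), MeOH, −78 °C → rt
Reagents that add atoms: tert-butyllithium, [Li]C(C)(C)C (lithium in 15 and 16 only)
Why: Proposed new method: a two-fold Zweifel olefination run as a double ring contraction, in which the two alkenyllithium termini of 15 add to the two boron atoms of 14 under high dilution to give the 12-membered bis(boronate) 16, iodine forms an iodonium ion at each alkenyl group, each boron-bound ring CH2 then makes an anti 1,2-shift from boron to carbon (ring 12 → 11 → 10, forming C4–C5 and C6–C7) and methoxide-induced anti elimination of boron and iodide releases both trisubstituted alkenes with inversion of the alkenyl geometry (3Z and 7Z); the closest known reaction is the intermolecular Zweifel olefination of alkenyllithiums with alkyl pinacol boronates, which has not been used to close or contract a carbocycle.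

Step 8
Reactants: 17 (1R,3Z,7Z,9S,10R)-9-[(tert-butyldimethylsilyl)oxy]-3,7-dimethyl-10-(propan-2-yl)cyclodeca-3,7-dien-1-ol; 18 tert-butyl(4-iodophenoxy)dimethylsilane; 19 carbon monoxide
Product: 20 (1R,3Z,7Z,9S,10R)-9-[(tert-butyldimethylsilyl)oxy]-3,7-dimethyl-10-(propan-2-yl)cyclodeca-3,7-dien-1-yl 4-[(tert-butyldimethylsilyl)oxy]benzoate
Conditions: 18 (2 equiv), CO (1 atm), Pd(OAc)2 (5 mol%), Xantphos (6 mol%), Et3N, DMAP (0.5 equiv), toluene, 60 °C
Reagents that add atoms: none
Why: Palladium-catalysed alkoxycarbonylation of an aryl iodide (oxidative addition, CO insertion to the aroylpalladium, DMAP-relayed acyl transfer to the only free hydroxyl at C1) builds the ester from CO without touching a stereocentre, and 60 °C stays below the temperature at which the 1,5-diene could undergo Cope rearrangement.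

Step 9
Reactants: 20 (1R,3Z,7Z,9S,10R)-9-[(tert-butyldimethylsilyl)oxy]-3,7-dimethyl-10-(propan-2-yl)cyclodeca-3,7-dien-1-yl 4-[(tert-butyldimethylsilyl)oxy]benzoate
Product: 21 (1R,3Z,7Z,9S,10S)-9-hydroxy-3,7-dimethyl-10-(propan-2-yl)cyclodeca-3,7-dien-1-yl 4-hydroxybenzoate
Conditions: HF·pyridine, pyridine, THF, 0 °C → rt
Reagents that add atoms: none
Why: Fluoride-mediated desilylation with buffered HF·pyridine removes the aryl and the C9 silyl ethers in one operation under conditions too mild for acyl migration from O1 to O9 or for transannular cyclisation.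

**Compound list**

1 | 3-methylbutanal | CC(C)CC=O | starting material
2 | but-2-ynal | CC#CC=O | starting material
3 | (2S,3R)-3-hydroxy-2-(propan-2-yl)hex-4-ynal | CC#C[C@H](O)[C@H](C(C)C)C=O | intermediate
4 | (2S,3R)-3-[(tert-butyldimethylsilyl)oxy]-2-(propan-2-yl)hex-4-ynal | CC#C[C@H](O[Si](C)(C)C(C)(C)C)[C@H](C(C)C)C=O | intermediate
5 | 3-bromoprop-1-yne | C#CCBr | starting material
6 | propa-1,2-dien-1-ylmagnesium bromide | C=C=C[Mg]Br | intermediate
7 | B-(propa-1,2-dien-1-yl)diisopinocampheylborane, both isopinocampheyl groups of the (−)-α-pinene series | C=C=CB([C@H]1C[C@H]2C[C@@H]([C@@H]1C)C2(C)C)[C@H]1C[C@H]2C[C@@H]([C@@H]1C)C2(C)C | intermediate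
8 | (4R,5R,6R)-6-[(tert-butyldimethylsilyl)oxy]-5-(propan-2-yl)nona-1,7-diyn-4-ol | CC#C[C@H](O[Si](C)(C)C(C)(C)C)[C@H](C(C)C)[C@H](O)CC#C | intermediate
9 | [(1E,4R,5R,6R)-6-[(tert-butyldimethylsilyl)oxy]-4-[(dimethylalumanyl)oxy]-2-methyl-5-(propan-2-yl)non-1-en-7-yn-1-yl]dimethylalumane | CC#C[C@H](O[Si](C)(C)C(C)(C)C)[C@H](C(C)C)[C@H](O[Al](C)C)C/C(C)=C/[Al](C)C | intermediate
10 | (1E,4R,5R,6R)-6-[(tert-butyldimethylsilyl)oxy]-1-iodo-2-methyl-5-(propan-2-yl)non-1-en-7-yn-4-ol | CC#C[C@H](O[Si](C)(C)C(C)(C)C)[C@H](C(C)C)[C@H](O)C/C(C)=C/I | intermediate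
11 | 10 after syn hydrozirconation of the alkyne: Cp2Zr(Cl) on C8 of the chain (methyl-bearing carbon, cis to the new H on C7, trans to C6) and the hydroxyl as O–Zr(Cl)Cp2 | C/C(=C\[C@H](O[Si](C)(C)C(C)(C)C)[C@H](C(C)C)[C@H](O[Zr](Cl)(C1C=CC=C1)C1C=CC=C1)C/C(C)=C/I)[Zr](Cl)(C1C=CC=C1)C1C=CC=C1 | intermediate
12 | (1E,4R,5R,6R,7E)-6-[(tert-butyldimethylsilyl)oxy]-1,8-diiodo-2-methyl-5-(propan-2-yl)nona-1,7-dien-4-ol | I/C(C)=C/[C@H](O[Si](C)(C)C(C)(C)C)[C@H](C(C)C)[C@H](O)C/C(C)=C/I | intermediate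
13 | ethene | C=C | starting material
14 | 2,2'-(ethane-1,2-diyl)bis(4,4,5,5-tetramethyl-1,3,2-dioxaborolane) | CC1(C)OB(CCB2OC(C)(C)C(C)(C)O2)OC1(C)C | intermediate
15 | 12 with both iodine atoms replaced by lithium (alkene geometry retained) and the hydroxyl as lithium alkoxide | [Li]/C(C)=C/[C@H](O[Si](C)(C)C(C)(C)C)[C@H](C(C)C)[C@H](O[Li])C/C(C)=C/[Li] | intermediate
16 | dilithium salt of the 12-membered cyclic bis(boronate): each former C–Li carbon of 15 bonded to one tetracoordinate pinacolato boron of the B–CH2CH2–B unit of 14, O-lithium alkoxide | C/C1=C\[C@H](O[Si](C)(C)C(C)(C)C)[C@H](C(C)C)[C@H](O[Li])C/C(C)=C/[B-]2(OC(C)(C)C(C)(C)O2)CC[B-]12OC(C)(C)C(C)(C)O2.[Li+].[Li+] | intermediate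
17 | (1R,3Z,7Z,9S,10R)-9-[(tert-butyldimethylsilyl)oxy]-3,7-dimethyl-10-(propan-2-yl)cyclodeca-3,7-dien-1-ol | C/C1=C/[C@H](O[Si](C)(C)C(C)(C)C)[C@H](C(C)C)[C@H](O)C/C(C)=C\CC1 | intermediate
18 | tert-butyl(4-iodophenoxy)dimethylsilane | CC(C)(C)[Si](C)(C)Oc1ccc(I)cc1 | starting material
19 | carbon monoxide | [C-]#[O+] | starting material
20 | (1R,3Z,7Z,9S,10R)-9-[(tert-butyldimethylsilyl)oxy]-3,7-dimethyl-10-(propan-2-yl)cyclodeca-3,7-dien-1-yl 4-[(tert-butyldimethylsilyl)oxy]benzoate | C/C1=C/[C@H](O[Si](C)(C)C(C)(C)C)[C@H](C(C)C)[C@H](OC(=O)c2ccc(O[Si](C)(C)C(C)(C)C)cc2)C/C(C)=C\CC1 | intermediate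
21 | (1R,3Z,7Z,9S,10S)-9-hydroxy-3,7-dimethyl-10-(propan-2-yl)cyclodeca-3,7-dien-1-yl 4-hydroxybenzoate | C/C1=C/[C@H](O)[C@H](C(C)C)[C@H](OC(=O)c2ccc(O)cc2)C/C(C)=C\CC1 | target

**Step count and risk**

Total steps: 9. Longest linear sequence: 8 (steps 1–5 and 7–9); step 6 is a one-step side branch.

Most likely to fail:

Step 7 (the new double ring contraction; risks are oligomeric boronate complexes in place of the 12-membered bis(boronate), and incomplete second 1,2-shift). The fallback sets out from 10 and comes back at 17, using only known reaction types. Lithiate 10 (tBuLi, 3.1 equiv, −78 °C), add an excess of 14 (3 equiv), then I2 and NaOMe. This ordinary intermolecular Zweifel olefination forms C4–C5 with inversion and gives the (Z)-homoallylic pinacol boronate F1. Trans-hydrosilylation of the remaining alkyne (Et3SiH, [Cp*Ru(MeCN)3]PF6, CH2Cl2) puts silicon on the methyl-bearing carbon, cis to the silyloxy-bearing carbon, and gives the alkenylsilane F2. Iododesilylation with N-iodosuccinimide (retention) gives the (Z)-alkenyl iodide F3. An intramolecular B-alkyl Suzuki–Miyaura macrocyclisation (Pd(OAc)2, RuPhos, K3PO4 or Cs2CO3, toluene/H2O, high dilution), which proceeds with retention at the alkenyl carbon, forms C6–C7 and gives 17.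

Step 3 (the addition that sets C1 has to override the 1,3-anti preference of the β-silyloxy aldehyde). The fallback sets out from 4 and comes back at 8. Run the matched addition with the enantiomeric borane made from (−)-Ipc2BOMe and allenylmagnesium bromide; it follows the substrate's own preference and gives the C1-epimeric (4S)-alcohol F4 cleanly. Mitsunobu inversion (4-nitrobenzoic acid, PPh3, DIAD, toluene) gives the inverted 4-nitrobenzoate F5, and K2CO3 in MeOH releases 8.

Step 8 (a hindered secondary macrocyclic alcohol as the limiting partner in a carbonylative esterification). The fallback sets out from 18 and 17 and comes back at 20. Lithiate 18 (tBuLi, Et2O, −78 °C) and quench with carbon dioxide to give 4-[(tert-butyldimethylsilyl)oxy]benzoic acid F6. Couple F6 with 17 by Yamaguchi esterification (2,4,6-trichlorobenzoyl chloride, Et3N, then DMAP, toluene, rt) to reach 20.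

**Further compounds**

F1 | step 7 | (4R,5R,6R,8Z)-4-[(tert-butyldimethylsilyl)oxy]-8-methyl-5-(propan-2-yl)-11-(4,4,5,5-tetramethyl-1,3,2-dioxaborolan-2-yl)undec-8-en-2-yn-6-ol | CC#C[C@H](O[Si](C)(C)C(C)(C)C)[C@H](C(C)C)[C@H](O)C/C(C)=C\CCB1OC(C)(C)C(C)(C)O1
F2 | step 7 | (2Z,4R,5R,6R,8Z)-4-[(tert-butyldimethylsilyl)oxy]-8-methyl-5-(propan-2-yl)-11-(4,4,5,5-tetramethyl-1,3,2-dioxaborolan-2-yl)-2-(triethylsilyl)undeca-2,8-dien-6-ol | C/C(=C/[C@H](O[Si](C)(C)C(C)(C)C)[C@H](C(C)C)[C@H](O)C/C(C)=C\CCB1OC(C)(C)C(C)(C)O1)[Si](CC)(CC)CC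
F3 | step 7 | (2Z,4R,5R,6R,8Z)-4-[(tert-butyldimethylsilyl)oxy]-2-iodo-8-methyl-5-(propan-2-yl)-11-(4,4,5,5-tetramethyl-1,3,2-dioxaborolan-2-yl)undeca-2,8-dien-6-ol | C/C(I)=C/[C@H](O[Si](C)(C)C(C)(C)C)[C@H](C(C)C)[C@H](O)C/C(C)=C\CCB1OC(C)(C)C(C)(C)O1
F4 | step 3 | (4S,5R,6R)-6-[(tert-butyldimethylsilyl)oxy]-5-(propan-2-yl)nona-1,7-diyn-4-ol | CC#C[C@H](O[Si](C)(C)C(C)(C)C)[C@H](C(C)C)[C@@H](O)CC#C
F5 | step 3 | (4R,5R,6R)-6-[(tert-butyldimethylsilyl)oxy]-5-(propan-2-yl)nona-1,7-diyn-4-yl 4-nitrobenzoate | CC#C[C@H](O[Si](C)(C)C(C)(C)C)[C@H](C(C)C)[C@H](OC(=O)c1ccc(cc1)[N+](=O)[O-])CC#C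
F6 | step 8 | 4-[(tert-butyldimethylsilyl)oxy]benzoic acid | CC(C)(C)[Si](C)(C)Oc1ccc(cc1)C(=O)O
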